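in all of them: free catalyst 10 mM
- alpha: starting material 0.40 M; second substrate 0.20 M; the very flask that is asked about, followed so far
- zeta: starting material 0.20 M; second substrate 0.20 M; run made earlier
- flask: starting material 0.40 M; second substrate 0.200 M

| run | time / min | target / % | starting material / % |
|---|---|---|---|
| alpha | 0.417 | 7.8 | 90.2 |
| alpha | 0.833 | 16.0 | 82.6 |
| alpha | 2.00 | 35.5 | 63.2 |
| alpha | 5.00 | 71.3 | 28.1 |
| zeta | 0.667 | 18.8 | 78.7 |
| zeta | 1.50 | 39.2 | 59.1 |
| zeta | 3.00 | 64.5 | 33.6 |
| zeta | 5.00 | 83.1 | 16.5 |

(each reading ± 0.3 percentage points)

- factor on the rate of making target when 30% of the starting material are converted if free catalyst is charged twice over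
- factor on the rate when 30% of the starting material are converted if free catalyst is charged at 1.0 mM instead

- steps under discussion: free catalyst <-> dormant form; starting material + free catalyst <-> catalyst intermediate A; catalyst intermediate B -> free catalyst + second product; second substrate + free catalyst <-> catalyst intermediate B; catalyst intermediate A -> free catalyst + target
- no earlier run changes the charge of free catalyst; that part of a forecast is a guess

- Do not take the factor on the rate for the factor on the charge: a flask with another charge of free catalyst reaches 30% conversion at another time, and the catalyst it has lost by then can differ.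
- Open the books on the 10 mM of catalyst in the flask. In the alpha run, starting material not yet found as target puts 8.00 mM in catalyst intermediate A at 0.417 min and 5.20 mM at 2.00 min. Intermediate A is the resting state at the first reading, so take the rate of target as proportional to it.
- Enter the loss. Alpha makes target at 0.0477 M min⁻¹ from 2.00 min to 5.00 min, and zeta at 0.0564 M min⁻¹ up to 0.667 min, with nearly equal mean starting material. Read this as a fade of 0.0525 min⁻¹ in working catalyst.
- Read the catalyst clock between the alpha readings: 1.59 min, the time to 30% conversion at 10 mM, taken inversely proportional to the charge.
- Go round with twice the charge: half the clock gives a factor of 2.09.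
- Go round at 1.0 mM: ten times the clock gives 15.9 min and a factor of 0.0472. Put the faded share back in: the time stretches to 22.2 min, and I commit to 0.0339, a guess.
- The forecast gives 2.05 (1.95 to 2.2) and 0.075 (0.03 to 0.1), lower than mine on the first factor and higher on the second: “That gives about 0.075, which is a guess.”

    free catalyst ⇌ dormant form (K = 2.00, k = 0.0100 s⁻¹)
    starting material + free catalyst ⇌ catalyst intermediate A (K = 50.0 M⁻¹, k = 2.30 M⁻¹ s⁻¹)
    catalyst intermediate B → free catalyst + second product (k = 0.670 s⁻¹)
    second substrate + free catalyst ⇌ catalyst intermediate B (K = 2.00 M⁻¹, k = 89.0 M⁻¹ s⁻¹)
    catalyst intermediate A → free catalyst + target (k = 0.190 s⁻¹)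

- The flask gives 2.16 and 0.0794, and its dormant form stands at 62.4% at 12.0 min and 66.7% at 120 min. The flask reaches 30% conversion at 1.56 min, against the clock's 1.59 min. With twice the free catalyst it takes 0.717 min, where half the clock gives 0.795 min.

The readings were generated by integration with made-up constants; the scatter is artificial.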